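**Retrosynthetic overview**

1. Target 22 ⇐ halogens installed last (Shi epoxide, bromide by SN2 opening, chloride via a bromonium ion) and vinyl carbinol made from a methyl ketone (asymmetric Corey–Chaykovsky epoxidation, ylide homologation) ⇐ bicyclic methyl ketone 15 ⇐ geminal diester 11 (two decarboxylations).
2. Key disconnection of 11 (7-oxabicyclo[2.2.1]heptane; C1 = methyl-bearing bridgehead, O7 = bridge): bonds C4–C5 and O7–C1 are made together from the acyclic aldehyde 9, which carries a cyclopropane-1,1-diester (strain-release formal [3+2]).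
3. 9 ⇐ (S)-carvone: its stereocentre becomes C2, two α′-alkylations build the quaternary C3, the isopropenyl group becomes the cyclopropane, and cleavage of the enone ring between C=O and C(CH3) frees the aldehyde and the methyl ketone.
4. Ring order: cyclopropane (step 3, temporary) → carvone ring opened (step 5) → oxolane and cyclohexane of the oxabicycle closed in one operation (step 6); afterwards only transient epoxides.
5. Enabling feature: the oxolane O7–C1–C6–C5–C4 inside the bicycle has a fully substituted, cation-stabilising ether carbon (C1, bearing CH3 and C2) two bonds from an unsubstituted CH2 (C5) that sits next to the CH–O bridgehead C4. C1/C6/C5 therefore map onto a donor–acceptor cyclopropane (C5 carrying a removable diester) and C4–O7 onto an aldehyde.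

Key step: step 6

Remark: centres that are destroyed or converge later (the cyclopropane carbon in 5–9, the carbinol carbons of 7 and 8, the CH(CO2H) carbon of 13 and 14) are left undefined in the SMILES because both epimers are carried on; the (S)-antipode of the lanthanum–lithium binaphthoxide catalyst is assumed to give the (S)-epoxide 16, and its mirror image is used if the sense is the reverse.

**Route**

Step 1
Reactants: 1 (S)-carvone; 2 5-iodo-2-methylpent-2-ene
Product: 3 trans-6-(4-methylpent-3-enyl)carvone
Conditions: LiN(iPr)2, THF, −78 °C; then 2, DMPU, −78 → −20 °C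
Reagents that add atoms: none
Why: Kinetic α′-deprotonation of the cross-conjugated enone and SN2 alkylation of the lithium enolate should place the chain mainly trans to the isopropenyl group, but this centre is re-enolised in step 2, so its configuration does not matter.

Step 2
Reactants: 3 trans-6-(4-methylpent-3-enyl)carvone
Product: 4 (5R,6S)-6-methyl-6-(4-methylpent-3-enyl)carvone
Conditions: LiN(iPr)2, THF, −78 °C; then MeI, −78 → 0 °C
Reagents that add atoms: iodomethane, CI
Why: Second enolate alkylation: iodomethane should approach the enolate face anti to the neighbouring isopropenyl group, so the methyl ends trans to it and the quaternary centre is set by the carvone stereocentre.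

Step 3
Reactants: 4 (5R,6S)-6-methyl-6-(4-methylpent-3-enyl)carvone
Product: 5 cyclopropane-1,1-diester enone
Conditions: Rh2(esp)2 (esp = α,α,α′,α′-tetramethyl-1,3-benzenedipropionate, 1 mol %), dimethyl diazomalonate (slow addition), CH2Cl2, 0 °C → rt
Reagents that add atoms: dimethyl diazomalonate, COC(=O)C(=[N+]=[N-])C(=O)OC
Why: Rhodium-carbenoid cyclopropanation: the bulky electrophilic malonate carbenoid should add to the 1,1-disubstituted alkene in preference to the trisubstituted side-chain alkene and the electron-poor enone; the new cyclopropane centre is not controlled and need not be, because both epimers converge in step 6.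

Step 4
Reactants: 5 cyclopropane-1,1-diester enone
Product: 7 α-hydroxy ketone, via lithium enolate 6 (not isolated)
Conditions: LiBH(s-Bu)3, THF, −78 °C; then 2-(phenylsulfonyl)-3-phenyloxaziridine, −78 → −40 °C; aq. NH4Cl
Reagents that add atoms: 2-(phenylsulfonyl)-3-phenyloxaziridine, O=S(=O)(N1OC1c1ccccc1)c1ccccc1
Why: Conjugate (1,4) hydride reduction of the hindered enone gives the regiodefined enolate 6, which is hydroxylated at carbon by the N-sulfonyloxaziridine (enolate α-hydroxylation); the new carbinol centre is removed in step 5.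

Step 5
Reactants: 7 α-hydroxy ketone
Product: 9 keto aldehyde with cyclopropane-1,1-diester, via 1,2-diol 8 (not isolated)
Conditions: NaBH4, MeOH, 0 °C → rt; acetone quench; then NaIO4, THF/H2O (pH 7), rt
Reagents that add atoms: none
Why: Borohydride reduction of the α-hydroxy ketone to the 1,2-diol 8 and periodate glycol cleavage (Malaprade reaction) open the ring between the former carbonyl carbon and C(OH)CH3, which gives a non-enolisable aldehyde on the quaternary carbon and a methyl ketone without touching the two set stereocentres.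

Step 6
Reactants: 9 keto aldehyde with cyclopropane-1,1-diester
Product: 11 7-oxabicyclo[2.2.1]heptane-2,2-diester, via oxocarbenium malonate zwitterion 10 (not isolated)
Conditions: Sc(OTf)3 (20 mol %), 4 Å MS, ClCH2CH2Cl, rt
Reagents that add atoms: none
Why: Sc(OTf)3 chelates the geminal diester and polarises the bond between the fully substituted cyclopropane carbon and the diester carbon; the aldehyde oxygen opens this strained bond at the tertiary terminus (5-exo-tet, first oxolane O7–C1–C2–C3–C4) to give the zwitterion 10, whose malonate carbon then adds to the oxocarbenium carbon C4 (6-exo-trig for the cyclohexane, 5-endo-trig for the second oxolane), so that strain release pays for both bonds. The closest known reaction type is the Lewis-acid-catalysed formal [3+2] cycloaddition of cyclopropane-1,1-diesters with aldehydes, including its intramolecular cross variant that gives oxa-bridged [n.2.1] bicycles. C1 is set in the C–O bond formation, where the CH2C(CO2Me)2 arm should settle trans to the adjacent C2 side chain, and because the fully substituted donor carbon ionises reversibly both cyclopropane epimers of 9 should funnel into the same zwitterion. C4 follows by geometric necessity, since the two-carbon tether can only reach the face of the oxocarbenium ring on which it stands. The step needs chemoselectivity for the aldehyde over the methyl ketone, secured by the faster five-membered oxocarbenium closure and the higher reactivity of aldehydes, and cleavage of the right cyclopropane bond, secured by the tertiary donor carbon. The favoured bicycle carries only the 4-methylpent-3-enyl chain endo (C2 side chain and C3 methyl exo, syn to oxygen), whereas the alternative would need two endo substituents.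

Step 7
Reactants: 11 7-oxabicyclo[2.2.1]heptane-2,2-diester
Product: 13 bicyclic monocarboxylic acid, via malonic acid 12 (not isolated)
Conditions: LiOH, THF/MeOH/H2O, 60 °C; aq. HCl to pH 2; then xylene, 140 °C
Reagents that add atoms: lithium hydroxide, [Li+].[OH-]
Why: Ester saponification followed by thermal decarboxylation of the malonic acid through its cyclic enol transition state, which avoids a free carbanion β to the bridging oxygen; the new CH(CO2H) centre is removed in step 8.

Step 8
Reactants: 13 bicyclic monocarboxylic acid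
Product: 15 bicyclic methyl ketone, via thiohydroxamate ester 14 (not isolated)
Conditions: 1-hydroxypyridine-2(1H)-thione, DCC, DMAP (cat.), CH2Cl2, dark, rt; then t-BuSH, hν (tungsten lamp), PhH, rt
Reagents that add atoms: none
Why: Barton decarboxylation: the thiohydroxamate ester fragments to a secondary alkyl radical that is reduced by the thiol faster than it can add to the remote alkene, which leaves CH2 at C5.

Step 9
Reactants: 15 bicyclic methyl ketone
Product: 16 (S)-2-methyloxirane
Conditions: Me3S(O)I, NaH, THF (ylide); (S)-LaLi3(binaphthoxide)3 (5 mol %), (2,4,6-(MeO)3C6H2)3P=O (5 mol %), 5 Å MS, THF, rt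
Reagents that add atoms: trimethylsulfoxonium iodide, C[S+](C)(C)=O.[I-]
Why: Catalytic asymmetric Corey–Chaykovsky epoxidation: the lanthanum–lithium binaphthoxide catalyst differentiates the methyl from the CH2CH2 branch of the ketone and so should set the remote (S)-centre by reagent control.

Step 10
Reactants: 16 (S)-2-methyloxirane
Product: 17 (S)-vinyl carbinol
Conditions: Me3SI, n-BuLi, THF, −10 °C → rt
Reagents that add atoms: trimethylsulfonium iodide, C[S+](C)C.[I-]
Why: Ring opening of the terminal epoxide at CH2 by dimethylsulfonium methylide and ylide-mediated loss of dimethyl sulfide (one-carbon homologation of an epoxide to an allylic alcohol) should give the vinyl carbinol with the C–O stereocentre untouched.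

Step 11
Reactants: 17 (S)-vinyl carbinol
Product: 18 triethylsilyl ether
Conditions: Et3SiOTf, 2,6-lutidine, CH2Cl2, −78 → 0 °C
Reagents that add atoms: triethylsilyl trifluoromethanesulfonate, CC[Si](CC)(CC)OS(=O)(=O)C(F)(F)F
Why: Silylation of the tertiary allylic alcohol with the silyl triflate protects it against ionisation and chlorination in step 14.

Step 12
Reactants: 18 triethylsilyl ether
Product: 19 (R)-3,3-dimethyloxirane
Conditions: D-fructose-derived Shi ketone (30 mol %), KHSO5 (Oxone), K2CO3, Bu4NHSO4, MeCN/CH2(OMe)2/aq. buffer (pH 10.5), 0 °C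
Reagents that add atoms: potassium peroxymonosulfate, [K+].OOS(=O)(=O)[O-]
Why: Shi epoxidation: the chiral dioxirane attacks the electron-rich trisubstituted alkene (the hindered monosubstituted vinyl group is inert) and by catalyst control should give the (R)-epoxide.

Step 13
Reactants: 19 (R)-3,3-dimethyloxirane
Product: 20 (S)-bromohydrin
Conditions: Li2NiBr4, THF, 0 °C → rt
Reagents that add atoms: dilithium tetrabromonickelate, [Li+].[Li+].[Ni+2].[Br-].[Br-].[Br-].[Br-]
Why: Bromide from the soft Li2NiBr4 reagent should open the epoxide by SN2 attack at the less substituted carbon with inversion, which gives the (S)-bromide and the tertiary alcohol.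

Step 14
Reactants: 20 (S)-bromohydrin
Product: 21 silyl-protected bromochloride
Conditions: 1-chloro-N,N,2-trimethylprop-1-en-1-amine, CH2Cl2, 0 °C → rt
Reagents that add atoms: 1-chloro-N,N,2-trimethylprop-1-en-1-amine, CC(C)=C(Cl)N(C)C
Why: Deoxychlorination with the α-chloroenamine under neutral conditions: the activated tertiary oxygen leaves with neighbouring-group participation of bromine, chloride opens the bromonium ion at the tertiary carbon, and the C–Br stereocentre is never broken (retention).

Step 15
Reactants: 21 silyl-protected bromochloride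
Product: 22 target
Conditions: HF·pyridine, pyridine/THF, 0 °C
Reagents that add atoms: none
Why: Fluoride-mediated desilylation of the tertiary silyl ether under buffered conditions should leave the halides, the ether bridge and the allylic alcohol intact.

**Compound list**

1 | (S)-carvone, (5S)-2-methyl-5-(prop-1-en-2-yl)cyclohex-2-en-1-one | CC1=CC[C@@H](CC1=O)C(C)=C | starting material
2 | 5-iodo-2-methylpent-2-ene | CC(C)=CCCI | starting material
3 | (5S,6R)-2-methyl-6-(4-methylpent-3-en-1-yl)-5-(prop-1-en-2-yl)cyclohex-2-en-1-one (trans, major epimer) | CC1=CC[C@H](C(C)=C)[C@@H](CCC=C(C)C)C1=O | intermediate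
4 | (5R,6S)-2,6-dimethyl-6-(4-methylpent-3-en-1-yl)-5-(prop-1-en-2-yl)cyclohex-2-en-1-one (6-methyl trans to isopropenyl) | CC1=CC[C@H](C(C)=C)[C@](C)(CCC=C(C)C)C1=O | intermediate
5 | dimethyl 2-[(1R,2S)-2,4-dimethyl-2-(4-methylpent-3-en-1-yl)-3-oxocyclohex-4-en-1-yl]-2-methylcyclopropane-1,1-dicarboxylate (both epimers at the cyclopropane carbon) | CC1=CC[C@H](C2(C)CC2(C(=O)OC)C(=O)OC)[C@](C)(CCC=C(C)C)C1=O | intermediate
6 | lithium enolate from 1,4-reduction of 5 (lithium cyclohex-1-en-1-olate) | [Li+].CC=1CC[C@H](C2(C)CC2(C(=O)OC)C(=O)OC)[C@](C)(CCC=C(C)C)C=1[O-] | intermediate (not isolated)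
7 | dimethyl 2-[(1R,2S)-4-hydroxy-2,4-dimethyl-2-(4-methylpent-3-en-1-yl)-3-oxocyclohexyl]-2-methylcyclopropane-1,1-dicarboxylate (epimers at C(OH)CH3 and at the cyclopropane carbon) | CC1(O)CC[C@H](C2(C)CC2(C(=O)OC)C(=O)OC)[C@](C)(CCC=C(C)C)C1=O | intermediate
8 | dimethyl 2-[(1R,2S)-3,4-dihydroxy-2,4-dimethyl-2-(4-methylpent-3-en-1-yl)cyclohexyl]-2-methylcyclopropane-1,1-dicarboxylate (epimer mixture) | CC1(O)CC[C@H](C2(C)CC2(C(=O)OC)C(=O)OC)[C@](C)(CCC=C(C)C)C1O | intermediate (not isolated)
9 | dimethyl 2-[(1R)-1-[(2S)-2,6-dimethyl-1-oxohept-5-en-2-yl]-4-oxopentyl]-2-methylcyclopropane-1,1-dicarboxylate (both epimers at the cyclopropane carbon) | CC(=O)CC[C@H](C1(C)CC1(C(=O)OC)C(=O)OC)[C@](C)(CCC=C(C)C)C=O | intermediate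
10 | scandium-bound zwitterion: 3,4-dihydro-2H-furan-1-ium (oxocarbenium) with a malonate enolate on the CH2 arm at the O-bearing quaternary carbon, arm trans to the 3-oxobutyl chain | CC(=O)CC[C@H]1[C@](C)(CCC=C(C)C)C=[O+][C@]1(C)CC(C(=O)OC)=C([O-])OC | intermediate (not isolated)
11 | dimethyl (1R,4R,5S,6S)-4,6-dimethyl-6-(4-methylpent-3-en-1-yl)-5-(3-oxobutyl)-7-oxabicyclo[2.2.1]heptane-2,2-dicarboxylate (3-oxobutyl and 6-methyl exo) | CC(=O)CC[C@H]1[C@](C)(CCC=C(C)C)[C@@H]2C(C(=O)OC)(C(=O)OC)C[C@@]1(C)O2 | intermediate
12 | (1R,4R,5S,6S)-4,6-dimethyl-6-(4-methylpent-3-en-1-yl)-5-(3-oxobutyl)-7-oxabicyclo[2.2.1]heptane-2,2-dicarboxylic acid | CC(=O)CC[C@H]1[C@](C)(CCC=C(C)C)[C@@H]2C(C(=O)O)(C(=O)O)C[C@@]1(C)O2 | intermediate (not isolated)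
13 | (1S,4R,5S,6S)-4,6-dimethyl-6-(4-methylpent-3-en-1-yl)-5-(3-oxobutyl)-7-oxabicyclo[2.2.1]heptane-2-carboxylic acid (C2 epimers) | CC(=O)CC[C@H]1[C@](C)(CCC=C(C)C)[C@@H]2C(C(=O)O)C[C@@]1(C)O2 | intermediate
14 | 2-thioxopyridin-1(2H)-yl ester of 13 | CC(=O)CC[C@H]1[C@](C)(CCC=C(C)C)[C@@H]2C(C(=O)ON3C=CC=CC3=S)C[C@@]1(C)O2 | intermediate (not isolated)
15 | 4-[(1R,2S,3S,4S)-1,3-dimethyl-3-(4-methylpent-3-en-1-yl)-7-oxabicyclo[2.2.1]heptan-2-yl]butan-2-one | CC(=O)CC[C@H]1[C@](C)(CCC=C(C)C)[C@@H]2CC[C@@]1(C)O2 | intermediate
16 | (1R,2S,3S,4S)-1,3-dimethyl-3-(4-methylpent-3-en-1-yl)-2-{2-[(2S)-2-methyloxiran-2-yl]ethyl}-7-oxabicyclo[2.2.1]heptane | C3O[C@@]3(C)CC[C@H]1[C@](C)(CCC=C(C)C)[C@@H]2CC[C@@]1(C)O2 | intermediate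
17 | (3S)-5-[(1R,2S,3S,4S)-1,3-dimethyl-3-(4-methylpent-3-en-1-yl)-7-oxabicyclo[2.2.1]heptan-2-yl]-3-methylpent-1-en-3-ol | C=C[C@@](C)(O)CC[C@H]1[C@](C)(CCC=C(C)C)[C@@H]2CC[C@@]1(C)O2 | intermediate
18 | triethylsilyl ether of 17 | C=C[C@@](C)(O[Si](CC)(CC)CC)CC[C@H]1[C@](C)(CCC=C(C)C)[C@@H]2CC[C@@]1(C)O2 | intermediate
19 | triethylsilyl ether with a 2-[(2R)-3,3-dimethyloxiran-2-yl]ethyl group at C3 of the bicycle | C=C[C@@](C)(O[Si](CC)(CC)CC)CC[C@H]1[C@](C)(CC[C@@H](O3)C3(C)C)[C@@H]2CC[C@@]1(C)O2 | intermediate
20 | triethylsilyl ether with a (3S)-3-bromo-4-hydroxy-4-methylpentyl group at C3 of the bicycle | C=C[C@@](C)(O[Si](CC)(CC)CC)CC[C@H]1[C@](C)(CC[C@H](Br)C(C)(C)O)[C@@H]2CC[C@@]1(C)O2 | intermediate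
21 | triethylsilyl ether of the target, with a (3S)-3-bromo-4-chloro-4-methylpentyl group | C=C[C@@](C)(O[Si](CC)(CC)CC)CC[C@H]1[C@](C)(CC[C@H](Br)C(C)(C)Cl)[C@@H]2CC[C@@]1(C)O2 | intermediate
22 | (3S)-5-[(1R,2S,3S,4S)-3-[(3S)-3-bromo-4-chloro-4-methylpentyl]-1,3-dimethyl-7-oxabicyclo[2.2.1]heptan-2-yl]-3-methylpent-1-en-3-ol | C=C[C@@](C)(O)CC[C@H]1[C@](C)(CC[C@H](Br)C(C)(C)Cl)[C@@H]2CC[C@@]1(C)O2 | target

**Step count and risks**

Total step count: 15. Longest linear sequence: 15 steps from (S)-carvone 1.

Steps most likely to fail: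

Step 6. A carbonyl-ene (Prins-type) cyclisation of the Lewis-acid-activated aldehyde onto the nucleophilic trisubstituted alkene of the 4-methylpent-3-enyl chain may outrun opening of the cyclopropane. The fallback sets out from 9 and takes the alkene out of play: pyridinium tribromide in CH2Cl2 at −78 °C should give the vicinal dibromide F1, the same Sc(OTf)3 annulation should then give the dibromo cycloadduct F2, and zinc dust in acetic acid/ether restores the alkene and comes back to the route at 11.

Step 13. Regiocontrol of the epoxide opening may be lost, through bromide attack at the tertiary carbon or a Lewis-acid-induced hydride shift to a ketone. The fallback sets out from 19 and reverses the order of halide introduction: pyridinium chloride in CH2Cl2 at 0 °C should open the epoxide at the tertiary carbon (Markovnikov sense) with the secondary carbinol retained, giving the chlorohydrin F3, and Appel bromination (CBr4, PPh3, CH2Cl2, 0 °C) inverts that carbinol to the (S)-bromide and comes back to the route at 21.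

Step 3. The carbenoid may discriminate poorly between the isopropenyl group and the trisubstituted side-chain alkene. The fallback sets out from 1 and cyclopropanates before the competing alkene exists: Rh2(esp)2 with dimethyl diazomalonate on carvone itself should give the cyclopropane diester F4, alkylation of its lithium enolate with 2 should give the 6-alkylated ketone F5, and methylation of F5 (LiN(iPr)2, MeI) comes back to the route at 5.

Further compounds
F1 | step 6 | dimethyl 2-[(1R)-1-[(2S)-5,6-dibromo-2,6-dimethyl-1-oxoheptan-2-yl]-4-oxopentyl]-2-methylcyclopropane-1,1-dicarboxylate (epimers at CHBr and at the cyclopropane carbon) | CC(=O)CC[C@H](C1(C)CC1(C(=O)OC)C(=O)OC)[C@](C)(CCC(Br)C(C)(C)Br)C=O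
F2 | step 6 | dimethyl (1R,4R,5S,6S)-6-(3,4-dibromo-4-methylpentyl)-4,6-dimethyl-5-(3-oxobutyl)-7-oxabicyclo[2.2.1]heptane-2,2-dicarboxylate (epimers at CHBr) | CC(=O)CC[C@H]1[C@](C)(CCC(Br)C(C)(C)Br)[C@@H]2C(C(=O)OC)(C(=O)OC)C[C@@]1(C)O2
F3 | step 13 | triethylsilyl ether of (3S)-5-[(1R,2S,3S,4S)-3-[(3R)-4-chloro-3-hydroxy-4-methylpentyl]-1,3-dimethyl-7-oxabicyclo[2.2.1]heptan-2-yl]-3-methylpent-1-en-3-ol | C=C[C@@](C)(O[Si](CC)(CC)CC)CC[C@H]1[C@](C)(CC[C@@H](O)C(C)(C)Cl)[C@@H]2CC[C@@]1(C)O2
F4 | step 3 | dimethyl 2-methyl-2-[(1S)-4-methyl-5-oxocyclohex-3-en-1-yl]cyclopropane-1,1-dicarboxylate (both epimers at the cyclopropane carbon) | CC1=CC[C@@H](CC1=O)C2(C)CC2(C(=O)OC)C(=O)OC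
F5 | step 3 | dimethyl 2-methyl-2-[(1S,2R)-4-methyl-2-(4-methylpent-3-en-1-yl)-3-oxocyclohex-4-en-1-yl]cyclopropane-1,1-dicarboxylate (trans, major epimer) | CC1=CC[C@H](C2(C)CC2(C(=O)OC)C(=O)OC)[C@@H](CCC=C(C)C)C1=O
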